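**Plan**

- Labels: C1 = quaternary C–CH3, C2 = CH2, C3 = CH–OAc, C4 = C(OH)(iPr), C5 = ring-fusion CH, C6 = CH–O-aroyl, C7=C8(CH3) = alkene, C9 = CH2, C10 = CH–OH. The cyclopentane is C1–C5 and the cycloheptene is C1, C5–C10.
- Cuts, in retrosynthetic order: the C6–O aroyl ester and the C3 acetate; the C8 methyl and the C7=C8 alkene (back to a C6 ketone); the C3/C4 diol (back to a C3=C4 alkene); then the fusion bond C1–C5.
- Enabling feature: the fusion bond C1–C5 lies next to the oxygen-bearing C6. Returning C1 from C5 to C6 turns the cis-fused five/seven ring pair into an angular-methyl decalin 5,6-diol, which maps onto (S)-Wieland–Miescher ketone (carbonyls at C10 and C4, alkene C5=C6).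
- Forward: both six-membered rings are bought. The isopropyl group is coupled onto C4, and one 1,2-shift of C1 from C6 to C5 then contracts one ring to the cyclopentene and expands the other to the cycloheptanone. No further ring is made; diol, C8 methyl/enone, ester and acetate follow.
- Stereochemistry: C1 is bought; C10 comes from borohydride reduction (O cis to the methyl); C5 from inversion in the shift, whose diol precursor is set by OsO4 anti to the methyl; C3/C4 from OsO4 on the convex face; C6 from Luche reduction on the convex face.

Key step: step 6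

Remark: β denotes the face of the bicycle that carries the C1 methyl group and α the opposite face; the C-labels above are used for the decalin precursors as well. The C8 configuration of enol ether 18 is erased in step 12 and is left unassigned.

**Route**

Step 1
Reactants: 1 (S)-Wieland–Miescher ketone
Product: 2 10β-hydroxy enone (C4 enone, C5=C6 alkene, C10 hydroxyl cis to the angular methyl)
Conditions: NaBH4 (0.3 equiv), EtOH, −10 °C
Reagents that add atoms: none
Why: Chemoselective borohydride reduction, in which the saturated C10 ketone is more electrophilic than the vinylogous C4 carbonyl and hydride adds axially on the face away from the angular methyl, so the new hydroxyl should stand equatorial and cis to the methyl.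

Step 2
Reactants: 2 10β-hydroxy enone
Product: 3 10β-silyloxy enone (TBS ether of 2)
Conditions: TBSCl, imidazole, DMF, rt
Reagents that add atoms: tert-butyldimethylsilyl chloride, CC(C)(C)[Si](C)(C)Cl
Why: Imidazole-promoted silylation of a secondary alcohol gives an ether that tolerates the amide bases, Grignard reagent, cuprate and oxidants used later; no stereocentre is touched.

Step 3
Reactants: 3 10β-silyloxy enone
Product: 5 C4 dienyl triflate (C3=C4–OTf, C5=C6), via lithium dienolate 4 (not isolated)
Conditions: LDA, THF, −78 °C; PhNTf2, −78 to 0 °C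
Reagents that add atoms: N-phenylbis(trifluoromethanesulfonimide), O=S(=O)(N(c1ccccc1)S(=O)(=O)C(F)(F)F)C(F)(F)F
Why: Kinetic α′-deprotonation at C3 by the hindered amide gives the cross-conjugated dienolate rather than the extended one, and O-sulfonylation with the triflimide is the standard enol triflate synthesis.

Step 4
Reactants: 5 C4 dienyl triflate
Product: 6 alkenyl triflate 5α,6α-diol (C3=C4–OTf kept; secondary C5–OH and angular C6–OH both on the face opposite the methyl)
Conditions: OsO4 (5 mol%), NMO, acetone/H2O, rt
Reagents that add atoms: osmium tetroxide (catalytic, transfers both oxygens), O=[Os](=O)(=O)=O; N-methylmorpholine N-oxide (reoxidant), C[N+]1([O-])CCOCC1; water, O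
Why: Upjohn dihydroxylation, in which the electrophilic oxidant should take the C5=C6 alkene because C3=C4 is deactivated by its triflyloxy group, and it adds syn on the face away from the axial angular methyl, setting C5 and C6.

Step 5
Reactants: 6 alkenyl triflate 5α,6α-diol; 7 isopropylmagnesium chloride
Product: 10 4-isopropyl-oct-3-alin-5α,6α-diol (C3=C4 alkene bearing isopropyl, allylic secondary C5–OH, angular tertiary C6–OH, 10β-OTBS), via triflate bis(chloromagnesium alkoxide) 8 (not isolated), via coupled bis(chloromagnesium alkoxide) 9 (not isolated)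
Conditions: 7 (3.5 equiv), Fe(acac)3 (10 mol%), THF/NMP, −30 to 0 °C
Reagents that add atoms: isopropylmagnesium chloride 7, CC(C)[Mg]Cl
Why: Iron-catalysed Kumada-type coupling of an alkenyl triflate with an alkyl Grignard reagent, in which the first two equivalents mask the diol as its magnesium alkoxide and the low-valent iron catalyst couples a secondary alkyl group quickly at low temperature with little isomerisation; no stereocentre changes.

Step 6
Reactants: 10 4-isopropyl-oct-3-alin-5α,6α-diol
Product: 12 cis-fused hydroazulen-6-one (C6 ketone in the seven-membered ring, C3=C4 cyclopentene bearing isopropyl, H5 cis to the C1 methyl, 10β-OTBS), via C5 mesylate 11 (not isolated)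
Conditions: Ms2O, Et3N, CH2Cl2, −40 to 0 °C; neutral buffer quench, crude product used at once
Reagents that add atoms: none
Why: Sulfonylation should take only the secondary allylic C5 hydroxyl (the angular C6 hydroxyl is tertiary and axial), and on warming the equatorial mesylate of 11 departs while the antiperiplanar C6–C1 bond moves to C5 and the C6 hydroxyl collapses to the ketone, a semipinacol (pinacol-type) rearrangement of a vicinal diol monosulfonate of the kind known to take angular-methyl decalins to hydroazulenones. Neither ring is made by cyclisation: the cyclohexene C1–C6 loses C6 and contracts to the cyclopentene C1–C5, and the cyclohexane gains C5 and expands to the cycloheptanone, both through the single 1,2-alkyl shift that creates the C1–C5 bond. The only new stereocentre, C5, is set by backside entry of the migrating C1 (inversion at C5, retention at C1), which should leave H5 on the methyl face and hence the cis ring fusion; the configuration it inverts was fixed by the osmylation of step 4. The step needs C1 and not C7 to migrate and a single C5 configuration, and both follow from the half-chair in which only the C6–C1 bond is antiperiplanar to the leaving group, the allylic position of C5 letting this happen under mild conditions. β-Elimination has no hydrogen available (C6 carries none, C4 is an alkene carbon) and the cis oxygens cannot close to an epoxide; because the product is a β,γ-unsaturated ketone with a labile C5–H, only a tertiary amine is present, the temperature stays at or below 0 °C, and chloride-free Ms2O avoids allylic substitution.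

Step 7
Reactants: 12 cis-fused hydroazulen-6-one
Product: 13 3β,4β-dihydroxy ketone (secondary C3–OH and tertiary C4–OH cis to H5 and to the C1 methyl; isopropyl on C4 α)
Conditions: OsO4 (5 mol%), NMO, acetone/H2O, 0 °C to rt
Reagents that add atoms: osmium tetroxide (catalytic, transfers both oxygens), O=[Os](=O)(=O)=O; N-methylmorpholine N-oxide (reoxidant), C[N+]1([O-])CCOCC1; water, O
Why: Upjohn dihydroxylation of the trisubstituted cyclopentene, expected on the convex β face of the cis-fused bicycle, anti to the allylic C5–C6 bond that covers the other face, which sets C3 and C4 and also removes the alkene that makes C5–H labile.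

Step 8
Reactants: 13 3β,4β-dihydroxy ketone
Product: 14 C3,C4 acetonide ketone
Conditions: 2-methoxypropene, PPTS (cat.), CH2Cl2, 0 °C to rt
Reagents that add atoms: 2-methoxypropene, COC(C)=C
Why: Acid-catalysed ketalisation of a cis-1,2-diol with an enol ether closes the five-membered acetonide readily even at the tertiary oxygen, and it protects the β-hydroxy ketone against retro-aldol cleavage in the base steps that follow.

Step 9
Reactants: 14 C3,C4 acetonide ketone
Product: 16 C6–C7 trimethylsilyl enol ether, via lithium C6–C7 enolate 15 (not isolated)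
Conditions: LDA, TMSCl, THF, −78 °C (in situ quench)
Reagents that add atoms: chlorotrimethylsilane, C[Si](C)(C)Cl
Why: Kinetic enolisation with internal silyl quench removes a proton from the C7 methylene and not from the C5 methine buried between two fully substituted carbons, so C5 is neither epimerised nor made to expel the C4 oxygen.

Step 10
Reactants: 16 C6–C7 trimethylsilyl enol ether
Product: 17 cyclohept-7-en-6-one (C6 ketone, C7=C8 alkene)
Conditions: Pd(OAc)2 (1.1 equiv), MeCN, rt
Reagents that add atoms: none
Why: Saegusa–Ito oxidation, in which the enol ether is transmetalated to a palladium enolate that loses a β-hydride from C8, the only position the fixed enolate regiochemistry allows.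

Step 11
Reactants: 17 cyclohept-7-en-6-one
Product: 18 8-methyl C6–C7 trimethylsilyl enol ether
Conditions: Me2CuLi (from MeLi and CuI), TMSCl, THF, −78 °C
Reagents that add atoms: lithium dimethylcuprate, [Li+].C[Cu-]C; chlorotrimethylsilane, C[Si](C)(C)Cl
Why: Chlorosilane-accelerated conjugate addition of a Gilman cuprate puts the methyl group on C8 and traps the enolate regiospecifically as the C6–C7 enol ether; the transient C8 stereocentre is of no consequence.

Step 12
Reactants: 18 8-methyl C6–C7 trimethylsilyl enol ether
Product: 19 8-methylcyclohept-7-en-6-one (β-methyl enone)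
Conditions: Pd(OAc)2 (1.1 equiv), MeCN, rt
Reagents that add atoms: none
Why: A second Saegusa–Ito oxidation, where the single C8 hydrogen is the only β-hydride available, restores the C7=C8 alkene with the methyl group now on C8.

Step 13
Reactants: 19 8-methylcyclohept-7-en-6-one
Product: 20 C6 allylic alcohol (6α-OH, trans to H5)
Conditions: NaBH4, CeCl3·7H2O, MeOH, −78 °C
Reagents that add atoms: none
Why: Luche reduction gives clean 1,2-addition to the enone, and hydride is expected on the convex β face (the face of H5 and the methyl), the concave face being occupied by the C4 isopropyl group, which sets C6.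

Step 14
Reactants: 21 4-hydroxybenzoic acid
Product: 23 4-(tert-butyldimethylsilyloxy)benzoic acid, via bis-silyl compound 22 (not isolated)
Conditions: TBSCl (2.5 equiv), imidazole, DMF, rt; then AcOH/THF/H2O, rt
Reagents that add atoms: tert-butyldimethylsilyl chloride, CC(C)(C)[Si](C)(C)Cl
Why: Exhaustive silylation followed by selective hydrolysis works because a silyl ester is far more labile to aqueous acid than an aryl silyl ether.

Step 15
Reactants: 20 C6 allylic alcohol; 23 4-(tert-butyldimethylsilyloxy)benzoic acid
Product: 24 fully protected C6 aroyl ester (acetonide, 10β-OTBS, aryl OTBS)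
Conditions: DCC, DMAP, CH2Cl2, 0 °C to rt
Reagents that add atoms: 4-(tert-butyldimethylsilyloxy)benzoic acid 23, O=C(O)c1ccc(O[Si](C)(C)C(C)(C)C)cc1
Why: Steglich esterification acylates the hindered secondary allylic alcohol on oxygen under neutral conditions, so the C6 configuration is retained and no allylic transposition is invited.

Step 16
Reactants: 24 fully protected C6 aroyl ester
Product: 25 C3,C4-diol ester
Conditions: AcOH/H2O (4:1), 40 °C
Reagents that add atoms: none
Why: Mild acid hydrolysis of the acetonide should spare the aryl silyl ether, the hindered neopentyl-type C10 silyl ether and the aroyl ester, a poor leaving group at this acidity.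

Step 17
Reactants: 25 C3,C4-diol ester
Product: 26 C3 acetate (tertiary C4–OH free, both silyl ethers in place)
Conditions: Ac2O, pyridine, DMAP (cat.), CH2Cl2, 0 °C to rt
Reagents that add atoms: acetic anhydride, CC(=O)OC(C)=O
Why: DMAP-catalysed acetylation reaches the only free secondary hydroxyl (C3) and leaves the tertiary C4 hydroxyl, flanked by the isopropyl group and the ring fusion, untouched.

Step 18
Reactants: 26 C3 acetate
Product: 27 target CNP0146780.2
Conditions: HF·pyridine, pyridine, THF, 0 °C to rt
Reagents that add atoms: none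
Why: Buffered fluoride desilylation cleaves the aryl and the secondary alkyl silyl ether in one operation without base, so neither ester is hydrolysed and the acetate does not migrate.

**Compound list**

1 | (S)-Wieland–Miescher ketone | C[C@]12CCC(=O)C=C1CCCC2=O | starting material
2 | 10β-hydroxy enone, (4aS,5S)-5-hydroxy-4a-methyl-4,4a,5,6,7,8-hexahydronaphthalen-2(3H)-one | C[C@]12CCC(=O)C=C1CCC[C@@H]2O | intermediate
3 | 10β-(tert-butyldimethylsilyloxy) enone | C[C@]12CCC(=O)C=C1CCC[C@@H]2O[Si](C)(C)C(C)(C)C | intermediate
4 | lithium cross-conjugated dienolate (C3=C4–OLi, C5=C6) | C[C@]12CC=C(O[Li])C=C1CCC[C@@H]2O[Si](C)(C)C(C)(C)C | intermediate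
5 | C4 dienyl triflate (C3=C4–OTf, C5=C6) | C[C@]12CC=C(OS(=O)(=O)C(F)(F)F)C=C1CCC[C@@H]2O[Si](C)(C)C(C)(C)C | intermediate
6 | alkenyl triflate 5α,6α-diol | C[C@]12CC=C(OS(=O)(=O)C(F)(F)F)[C@@H](O)[C@]1(O)CCC[C@@H]2O[Si](C)(C)C(C)(C)C | intermediate
7 | isopropylmagnesium chloride | CC(C)[Mg]Cl | starting material
8 | bis(chloromagnesium alkoxide) of triflate diol 6 | C[C@]12CC=C(OS(=O)(=O)C(F)(F)F)[C@@H](O[Mg]Cl)[C@]1(O[Mg]Cl)CCC[C@@H]2O[Si](C)(C)C(C)(C)C | intermediate
9 | bis(chloromagnesium alkoxide) of isopropyl diol 10 | C[C@]12CC=C(C(C)C)[C@@H](O[Mg]Cl)[C@]1(O[Mg]Cl)CCC[C@@H]2O[Si](C)(C)C(C)(C)C | intermediate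
10 | 4-isopropyl-oct-3-alin-5α,6α-diol, 10β-OTBS | C[C@]12CC=C(C(C)C)[C@@H](O)[C@]1(O)CCC[C@@H]2O[Si](C)(C)C(C)(C)C | intermediate
11 | C5 mesylate of diol 10 | C[C@]12CC=C(C(C)C)[C@@H](OS(C)(=O)=O)[C@]1(O)CCC[C@@H]2O[Si](C)(C)C(C)(C)C | intermediate
12 | cis-fused hydroazulen-6-one (C3=C4 alkene with isopropyl, 5β-H, 10β-OTBS) | CC(C)C1=CC[C@]2(C)[C@@H](O[Si](C)(C)C(C)(C)C)CCCC(=O)[C@@H]21 | intermediate
13 | 3β,4β-dihydroxy hydroazulen-6-one | O[C@H]1C[C@]2(C)[C@@H](O[Si](C)(C)C(C)(C)C)CCCC(=O)[C@@H]2[C@]1(O)C(C)C | intermediate
14 | C3,C4 acetonide of the hydroazulen-6-one | CC1(C)O[C@H]2C[C@]3(C)[C@@H](O[Si](C)(C)C(C)(C)C)CCCC(=O)[C@@H]3[C@]2(O1)C(C)C | intermediate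
15 | lithium C6–C7 enolate of 14 | CC1(C)O[C@H]2C[C@]3(C)[C@@H](O[Si](C)(C)C(C)(C)C)CCC=C(O[Li])[C@@H]3[C@]2(O1)C(C)C | intermediate
16 | C6–C7 trimethylsilyl enol ether | CC1(C)O[C@H]2C[C@]3(C)[C@@H](O[Si](C)(C)C(C)(C)C)CCC=C(O[Si](C)(C)C)[C@@H]3[C@]2(O1)C(C)C | intermediate
17 | cyclohept-7-en-6-one (acetonide, 10β-OTBS) | CC1(C)O[C@H]2C[C@]3(C)[C@@H](O[Si](C)(C)C(C)(C)C)CC=CC(=O)[C@@H]3[C@]2(O1)C(C)C | intermediate
18 | 8-methyl C6–C7 trimethylsilyl enol ether (C8 unassigned) | CC1(C)O[C@H]2C[C@]3(C)[C@@H](O[Si](C)(C)C(C)(C)C)CC(C)C=C(O[Si](C)(C)C)[C@@H]3[C@]2(O1)C(C)C | intermediate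
19 | 8-methylcyclohept-7-en-6-one (acetonide, 10β-OTBS) | CC1(C)O[C@H]2C[C@]3(C)[C@@H](O[Si](C)(C)C(C)(C)C)CC(C)=CC(=O)[C@@H]3[C@]2(O1)C(C)C | intermediate
20 | C6 allylic alcohol (6α-OH) | CC1(C)O[C@H]2C[C@]3(C)[C@@H](O[Si](C)(C)C(C)(C)C)CC(C)=C[C@H](O)[C@@H]3[C@]2(O1)C(C)C | intermediate
21 | 4-hydroxybenzoic acid | O=C(O)c1ccc(O)cc1 | starting material
22 | tert-butyldimethylsilyl 4-(tert-butyldimethylsilyloxy)benzoate | CC(C)(C)[Si](C)(C)OC(=O)c1ccc(O[Si](C)(C)C(C)(C)C)cc1 | intermediate
23 | 4-(tert-butyldimethylsilyloxy)benzoic acid | O=C(O)c1ccc(O[Si](C)(C)C(C)(C)C)cc1 | intermediate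
24 | fully protected C6 aroyl ester | CC1(C)O[C@H]2C[C@]3(C)[C@@H](O[Si](C)(C)C(C)(C)C)CC(C)=C[C@H](OC(=O)c4ccc(O[Si](C)(C)C(C)(C)C)cc4)[C@@H]3[C@]2(O1)C(C)C | intermediate
25 | C3,C4-diol ester (both silyl ethers in place) | O[C@H]1C[C@]2(C)[C@@H](O[Si](C)(C)C(C)(C)C)CC(C)=C[C@H](OC(=O)c3ccc(O[Si](C)(C)C(C)(C)C)cc3)[C@@H]2[C@]1(O)C(C)C | intermediate
26 | C3 acetate, bis-silyl ether | CC(=O)O[C@H]1C[C@]2(C)[C@@H](O[Si](C)(C)C(C)(C)C)CC(C)=C[C@H](OC(=O)c3ccc(O[Si](C)(C)C(C)(C)C)cc3)[C@@H]2[C@]1(O)C(C)C | intermediate
27 | CNP0146780.2 | CC(=O)O[C@H]1C[C@]2(C)[C@@H](O)CC(C)=C[C@H](OC(=O)c3ccc(O)cc3)[C@@H]2[C@]1(O)C(C)C | target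

**Count and risks**

Total step count: 18. Longest linear sequence: 17 steps (steps 1–13 and 15–18, from 1 to 27); step 14 makes the acid on a side branch.

Steps most likely to fail:

1. Step 6. The β,γ-unsaturated ketone may be lost during or after the shift, by base-mediated migration of the C3=C4 double bond into conjugation with the C6 carbonyl or by epimerisation at C5. Ionisation ahead of migration could also divert the allylic mesylate. The fallback keeps the same 1,2-shift but never leaves the ketone free. Setting out from 10, mesylate 11 is generated at −78 °C (MsCl, Et3N, CH2Cl2) and treated in the same flask with Et3Al and then i-Bu2AlH. This is an organoaluminium-promoted pinacol-type rearrangement with reduction of the aluminium-bound ketone, and should give the hydroazulen-6-ol F1 (C6 configuration immaterial). Osmylation (OsO4, NMO) would give the triol F2, 2-methoxypropene with PPTS the acetonide alcohol F3, and Dess–Martin periodinane would return the sequence to the route at ketone 14.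

2. Step 5. The coupling may fail at a hindered alkenyl triflate flanked by a magnesium alkoxide, through reduction of the triflate, sulfur–oxygen cleavage, or isomerisation of the secondary alkyl group. The fallback sets out from 6 and joins the carbon–carbon bond with an sp2 partner. Suzuki–Miyaura coupling with isopropenylboronic acid pinacol ester (Pd(dppf)Cl2, K3PO4, dioxane/H2O) tolerates the free diol and should give the isopropenyl diene diol F4. Hydrogenation with RhCl(PPh3)3 under H2 should saturate only the 1,1-disubstituted alkene and leave the trisubstituted ring alkene, returning to the route at 10.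

3. Step 13. Hydride delivery may show poor facial selectivity, or prefer the concave face. The fallback sets out from 19. The C6-epimeric allylic alcohol F5, the product of hydride addition on the other face, is esterified with inversion by a Mitsunobu reaction with acid 23 (PPh3, DIAD, toluene, 0 °C to rt). This reaches 24 directly and replaces steps 13 and 15.

**Further compounds**

F1 | step 6 | cis-fused hydroazulen-6-ol (C3=C4 alkene with isopropyl, 10β-OTBS, C6 unassigned) | CC(C)C1=CC[C@]2(C)[C@@H](O[Si](C)(C)C(C)(C)C)CCCC(O)[C@@H]21
F2 | step 6 | 3β,4β,6-triol (10β-OTBS, C6 unassigned) | O[C@H]1C[C@]2(C)[C@@H](O[Si](C)(C)C(C)(C)C)CCCC(O)[C@@H]2[C@]1(O)C(C)C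
F3 | step 6 | C3,C4 acetonide 6-alcohol (C6 unassigned) | CC1(C)O[C@H]2C[C@]3(C)[C@@H](O[Si](C)(C)C(C)(C)C)CCCC(O)[C@@H]3[C@]2(O1)C(C)C
F4 | step 5 | 4-isopropenyl-oct-3-alin-5α,6α-diol, 10β-OTBS | C[C@]12CC=C(C(C)=C)[C@@H](O)[C@]1(O)CCC[C@@H]2O[Si](C)(C)C(C)(C)C
F5 | step 13 | C6-epimeric allylic alcohol (6β-OH) | CC1(C)O[C@H]2C[C@]3(C)[C@@H](O[Si](C)(C)C(C)(C)C)CC(C)=C[C@@H](O)[C@@H]3[C@]2(O1)C(C)C
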